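The readings come from a simulation with constants of no real substance; the scatter is artificial.

- A leftover set me off: at 60.0 s the eta run still held 24.4% of its substrate, while target was slowing at 31.3%.

common to all: substrate 0.30 M (fed, over 15 s); free catalyst 2.8 mol%
- beta: partner 0.070 equiv; temperature 10 °C; run made earlier; the fed solution adds 0.25 times the starting volume
- eta: partner 0.32 equiv; temperature 21 °C; run made earlier; the fed solution adds 0.25 times the starting volume
- south-west: partner 0.500 equiv; at 5 °C until 15 s, from then on at 25 °C; the fed solution adds 0.25 times the starting volume; time 5.0 min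
- north-east: partner 0.120 equiv; at 5 °C throughout; the fed solution adds 0.25 times the starting volume; time 5.0 min

beta run (percent of the substrate charged)

| time / min | target / % | substrate / % |
|---|---|---|
| 0.200 | 2.1 | 71.9 |
| 0.333 | 3.8 | 85.1 |
| 0.500 | 5.8 | 77.7 |
| 0.667 | 6.5 | 72.0 |
| 1.00 | 6.4 | 62.5 |
| 1.50 | 7.0 | 51.5 |
| 2.50 | 7.3 | 37.9 |

eta run (percent of the substrate charged)

| time / s | target / % | substrate / % |
|---|---|---|
| 10.0 | 9.9 | 48.7 |
| 15.0 | 16.6 | 69.1 |
| 20.0 | 21.7 | 56.2 |
| 25.0 | 26.0 | 47.7 |
| 40.0 | 29.7 | 32.5 |
| 60.0 | 31.3 | 24.4 |

(readings scatter by 0.3 percentage points)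

- which of the two ends with the higher amount of target, in percent of the substrate charged ("neither" if they lie within 2 percentage points) (south-west / north-east / neither)
- target at the end, in percent of the substrate charged, south-west
- target at the end, in percent of the substrate charged, north-east

- charges are per starting volume, the dose included; the dosed solution carries all of it
- the earlier runs were read with a standard deviation of 0.3 percentage points
- percentages count the whole charge, also what has not yet gone in

- The beta run showed the same puzzle: from 1.00 min to 2.50 min substrate fell by 25 percentage points, but target rose by 0.9 points, two numbers that don't seem to belong to one reaction.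
- I divided the eta run's last target reading by its partner charge, which gave 0.978, and called this the yield per equivalent; the beta run read 1.04.
- So I read partner as the limiting reagent, with target following its charge, and took the further fall of substrate as a second road that yields no target.
- For south-west, with 0.500 equiv of partner, the yield per equivalent gave me 48.9%; for north-east, with 0.120 equiv, it gave 11.7%.
- I assumed that 5.0 min was enough, being longer than the beta run's 2.50 min, though north-east's 5 °C is colder than that run's 10 °C.
- The forecast, holding that “partner is limiting and reacts 1:1”, gave 49.3% for south-west and 11.9% for north-east, and so chose south-west.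
- The flasks gave 46.5% in south-west and 12.0% in north-east, so south-west ended higher, as forecast.

    substrate + free catalyst ⇌ catalyst intermediate A (K = 230 M⁻¹, k = 3.28 M⁻¹ s⁻¹, Ea = 51.0 kJ mol⁻¹, ΔH = −56.0 kJ mol⁻¹)
    partner + catalyst intermediate A → catalyst intermediate B (k = 8.31 M⁻¹ s⁻¹, Ea = 45.0 kJ mol⁻¹)
    catalyst intermediate B ⇌ by-product + catalyst intermediate C (K = 0.530 M, k = 3.44 s⁻¹, Ea = 67.0 kJ mol⁻¹, ΔH = −13.0 kJ mol⁻¹)
    catalyst intermediate C → free catalyst + target (k = 0.911 s⁻¹, Ea = 63.0 kJ mol⁻¹)
    partner + free catalyst + target → free catalyst + over-reaction product (k = 6.36 M⁻² s⁻¹, Ea = 37.0 kJ mol⁻¹)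
    substrate ⇌ dormant form (K = 4.00, k = 0.00424 s⁻¹, Ea = 73.0 kJ mol⁻¹, ΔH = −14.0 kJ mol⁻¹)
    (constants at 5 °C)

- The end values gave a yield per equivalent of 0.930 in south-west and 1.000 in north-east. Given south-west's equivalents of partner, north-east ended at 46.7% instead of 12.0%, a rise of 35 points, the largest single effect in the gap between the two flasks. Given south-west's temperature programme, north-east stayed at 11.9%.
- For the neighbour of north-east with 0.300 equiv of partner, the yield per equivalent gives 29.3%; the computed flask ends at 29.4%.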